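**Retrosynthetic overview**
1. The target is the C6 isobutyrate of a 4,6-diol, which comes from hydroxyl-directed reduction of a 1,6-diketo germacranolide.
2. Key disconnection: the ten-membered ring arises from a seven-membered 2,2-disubstituted cycloheptane-1,3-dione by zinc-mediated intramolecular allylation of C6=O and retro-aldol cleavage of C6–C10. This three-carbon ring expansion also sets the cis lactone fusion.
3. The allyl donor (a bromomethyl butenolide on a CH2 arm at C10) comes from C10 allylation, ozonolysis, asymmetric chromium-catalysed 2-(methoxycarbonyl)allylation/lactonisation (sets C8) and allylic bromination.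
4. The cycloheptanedione comes from (S)-3-hydroxy-3-methylcyclopentanone by ketene [2+2]/retro-aldol two-carbon ring expansion; C4 comes from asymmetric conjugate boration of 3-methylcyclopent-2-enone.
5. Ring order: cyclopentane, then fused cyclobutanone, then cycloheptanedione, then butyrolactone, then the ten-membered carbocycle.

Assumption: germacrane numbering is used throughout (C1 ketone, C4 tertiary carbinol, C6 ester carbinol, C7/C8 lactone ring fusion, C10 CHMe, C11–C13 acrylate carbons); the target is then (4S,6R,7S,8S,10R) with a cis-fused lactone and is treated as the open keto-alcohol.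

**Route**

Step 1
Reactants: 1 3-methylcyclopent-2-en-1-one
Product: 3 (S)-3-hydroxy-3-methylcyclopentan-1-one, via boronate 2 (not isolated)
Conditions: B2pin2, [Cu(MeCN)4]PF6 (5 mol %), (R,R)-QuinoxP* (6 mol %; the enantiomer that gives the (R)-boronate), LiOtBu (10 mol %), MeOH, DMSO, rt; then NaBO3·4H2O, THF–H2O, 0 °C → rt
Reagents that add atoms: bis(pinacolato)diboron, CC1(C)OB(OC1(C)C)B1OC(C)(C)C(C)(C)O1; sodium perborate, [Na+].[O-]OB=O
Why: Copper-catalysed asymmetric conjugate boration of the β,β-disubstituted cyclic enone with a chiral bisphosphine sets the quaternary C4 centre as the (R)-boronate, and perborate oxidation replaces boron by hydroxyl with retention to give the (S)-tertiary alcohol.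

Step 2
Reactants: 3 (S)-3-hydroxy-3-methylcyclopentan-1-one
Product: 4 (S)-trimethyl{[4-methyl-4-(trimethylsilyloxy)cyclopent-1-en-1-yl]oxy}silane
Conditions: LDA (2.2 equiv), TMSCl (2.6 equiv), THF, −78 → 0 °C
Reagents that add atoms: chlorotrimethylsilane, C[Si](C)(C)Cl
Why: In situ-quench enolisation/silylation forms the silyl enol ether and caps the tertiary alcohol without touching C4, and either enol ether regioisomer leads to the same dione in step 4.

Step 3
Reactants: 4 (S)-trimethyl{[4-methyl-4-(trimethylsilyloxy)cyclopent-1-en-1-yl]oxy}silane; 5 2-chloropropanoyl chloride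
Product: 7 (3S)-7-chloro-3,7-dimethyl-1,3-bis(trimethylsilyloxy)bicyclo[3.2.0]heptan-6-one, via chloro(methyl)ketene 6 (not isolated)
Conditions: Et3N, hexane, 25 °C, slow addition of 5
Reagents that add atoms: none
Why: Ketene–silyl enol ether [2+2] cycloaddition of the ketene generated in the flask is regioselective (ketene carbonyl carbon to the enol β-carbon), and its three new stereocentres are all erased in step 4.

Step 4
Reactants: 7 (3S)-7-chloro-3,7-dimethyl-1,3-bis(trimethylsilyloxy)bicyclo[3.2.0]heptan-6-one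
Product: 9 (5S)-5-hydroxy-2,5-dimethylcycloheptane-1,3-dione, via dechlorinated cyclobutanone 8 (not isolated)
Conditions: Zn dust, AcOH, iPrOH–H2O, 0 °C → rt; then 50 °C
Reagents that add atoms: none
Why: Zinc reduction removes the α-chlorine and the β-silyloxy cyclobutanone then undergoes desilylative retro-aldol cleavage of the ring-fusion bond (De Mayo-type two-carbon ring expansion) to the cycloheptane-1,3-dione, with C4 remote from every bond that changes.

Step 5
Reactants: 9 (5S)-5-hydroxy-2,5-dimethylcycloheptane-1,3-dione; 10 allyl methyl carbonate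
Product: 11 (5S)-5-hydroxy-2,5-dimethyl-2-(prop-2-en-1-yl)cycloheptane-1,3-dione
Conditions: Pd(PPh3)4 (2 mol %), THF, rt
Reagents that add atoms: none
Why: Tsuji–Trost allylation of the acidic 2-methyl-1,3-dione under neutral decarboxylative conditions gives clean C-allylation, and the quaternary C10 centre may form as either epimer because it is re-formed in step 9.

Step 6
Reactants: 11 (5S)-5-hydroxy-2,5-dimethyl-2-(prop-2-en-1-yl)cycloheptane-1,3-dione
Product: 13 2-[(4S)-4-hydroxy-1,4-dimethyl-2,7-dioxocycloheptyl]acetaldehyde, via ozonide 12 (not isolated)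
Conditions: O3, CH2Cl2, −78 °C; then Me2S, −78 °C → rt
Reagents that add atoms: ozone, [O-][O+]=O
Why: Ozonolysis with reductive work-up cleaves the only alkene to the aldehyde and creates no stereocentre.

Step 7
Reactants: 13 2-[(4S)-4-hydroxy-1,4-dimethyl-2,7-dioxocycloheptyl]acetaldehyde; 14 methyl 2-(bromomethyl)prop-2-enoate
Product: 16 (5S)-5-hydroxy-2,5-dimethyl-2-{[(2S)-4-methylidene-5-oxooxolan-2-yl]methyl}cycloheptane-1,3-dione, via silyl ether 15 (not isolated)
Conditions: CrCl2 (10 mol %), tBu-carbazole-bis(oxazoline) ligand (11 mol %; the enantiomer that gives 8S), Mn powder, TMSCl, THF, rt; then 1 M HCl, THF, rt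
Reagents that add atoms: chlorotrimethylsilane, C[Si](C)(C)Cl
Why: Catalytic asymmetric Nozaki–Hiyama–Kishi 2-(alkoxycarbonyl)allylation is selective for the aldehyde over the ketones, the chiral chromium–bis(oxazoline) complex sets C8 (S) by reagent control, and acid work-up closes the α-methylene-γ-butyrolactone.

Step 8
Reactants: 16 (5S)-5-hydroxy-2,5-dimethyl-2-{[(2S)-4-methylidene-5-oxooxolan-2-yl]methyl}cycloheptane-1,3-dione
Product: 17 (5S)-2-{[(2S)-4-(bromomethyl)-5-oxo-2,5-dihydrofuran-2-yl]methyl}-5-hydroxy-2,5-dimethylcycloheptane-1,3-dione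
Conditions: NBS (1.05 equiv), AIBN (5 mol %), PhCF3, 80 °C
Reagents that add atoms: N-bromosuccinimide, O=C1CCC(=O)N1Br
Why: Wohl–Ziegler allylic bromination abstracts the allylic C7 hydrogen and delivers bromine to the methylene terminus with allylic transposition (as β-pinene gives myrtenyl bromide), no stereocentre is touched, and either allylic bromide isomer gives the same allylzinc in step 9.

Step 9
Reactants: 17 (5S)-2-{[(2S)-4-(bromomethyl)-5-oxo-2,5-dihydrofuran-2-yl]methyl}-5-hydroxy-2,5-dimethylcycloheptane-1,3-dione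
Product: 20 (4S,7S,8S,10R)-4-hydroxy-1,6-dioxogermacr-11(13)-en-12,8-olide, via allylzinc bromide 18 (not isolated), via zinc aldolate 19 (not isolated)
Conditions: Zn dust (TMSCl-activated), LiCl, THF (0.01 M), 0 → 40 °C; then AcOH, −40 °C
Reagents that add atoms: zinc, [Zn]
Why: Proposed new method: zinc insertion gives the butenolide-derived 2-(alkoxycarbonyl)allylzinc 18, whose γ-carbon C7 adds 5-exo to the only free dione carbonyl C6 (C1 is masked as the hemiketal with the C4 hydroxyl) through a cis-bicyclo[3.3.0] transition state that puts H7 cis to H8 (7S from 8S); the zinc aldolate 19, whose alkoxide is β to the C1 carbonyl across the quaternary C10, then relieves the strain of three contiguous fully substituted carbons by retro-aldol cleavage of C6–C10, a net three-carbon ring expansion from seven to ten members, and cold AcOH protonation of the resulting C1 zinc enolate sets the epimerisable C10 centre (10R, expected to be the thermodynamic α-methyl ketone epimer and correctable by equilibration); the closest known reaction types are the Trost fluoride-triggered allylsilane addition–fragmentation three-carbon ring expansion, the Dowd–Beckwith ring expansion, and Barbier reactions of 3-(bromomethyl)furan-2(5H)-ones that give β-substituted α-methylene-γ-butyrolactones.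

Step 10
Reactants: 20 (4S,7S,8S,10R)-4-hydroxy-1,6-dioxogermacr-11(13)-en-12,8-olide
Product: 21 (4S,6R,7R,8S,10R)-4,6-dihydroxy-1-oxogermacr-11(13)-en-12,8-olide
Conditions: Me4NBH(OAc)3, AcOH–MeCN (1:1), −30 °C
Reagents that add atoms: none
Why: Evans–Saksena hydroxyl-directed reduction, in which the 4α-hydroxyl binds the triacetoxyborohydride and delivers hydride to the α-face of the β-hydroxy ketone to give the 1,3-anti diol (6β-OH, 6R), while the undirected C1 ketone and the enoate are not reduced.

Step 11
Reactants: 21 (4S,6R,7R,8S,10R)-4,6-dihydroxy-1-oxogermacr-11(13)-en-12,8-olide; 22 2-methylpropanoyl chloride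
Product: 23 (4S,6R,7S,8S,10R)-4-hydroxy-6-(2-methylpropanoyloxy)-1-oxogermacr-11(13)-en-12,8-olide (CNP0293926.1)
Conditions: pyridine, DMAP (10 mol %), CH2Cl2, 0 °C
Reagents that add atoms: none
Why: DMAP-catalysed acylation esterifies the only secondary alcohol with retention at C6 (the tertiary C4 hydroxyl is inert), and at 0 °C it should outpace translactonisation to the 12,6-olide.

**Compound list**
1 | 3-methylcyclopent-2-en-1-one | CC1=CC(=O)CC1 | starting material
2 | (R)-3-methyl-3-(4,4,5,5-tetramethyl-1,3,2-dioxaborolan-2-yl)cyclopentan-1-one | O=C1CC[C@](C)(B2OC(C)(C)C(C)(C)O2)C1 | intermediate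
3 | (S)-3-hydroxy-3-methylcyclopentan-1-one | O=C1CC[C@](C)(O)C1 | intermediate
4 | (S)-trimethyl{[4-methyl-4-(trimethylsilyloxy)cyclopent-1-en-1-yl]oxy}silane (major enol ether regioisomer) | C[Si](C)(C)OC1=CC[C@](C)(O[Si](C)(C)C)C1 | intermediate
5 | 2-chloropropanoyl chloride (racemic) | CC(Cl)C(Cl)=O | starting material
6 | chloro(methyl)ketene | CC(Cl)=C=O | intermediate
7 | (3S)-7-chloro-3,7-dimethyl-1,3-bis(trimethylsilyloxy)bicyclo[3.2.0]heptan-6-one (mixture at C1, C5, C7) | C[C@]1(O[Si](C)(C)C)CC2C(=O)C(C)(Cl)C2(O[Si](C)(C)C)C1 | intermediate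
8 | (3S)-3,7-dimethyl-1,3-bis(trimethylsilyloxy)bicyclo[3.2.0]heptan-6-one (mixture at C1, C5, C7) | C[C@]1(O[Si](C)(C)C)CC2C(=O)C(C)C2(O[Si](C)(C)C)C1 | intermediate
9 | (5S)-5-hydroxy-2,5-dimethylcycloheptane-1,3-dione (C2 epimers, in equilibrium with enol and bicyclic hemiketal forms) | CC1C(=O)CC[C@](C)(O)CC1=O | intermediate
10 | allyl methyl carbonate | C=CCOC(=O)OC | starting material
11 | (5S)-5-hydroxy-2,5-dimethyl-2-(prop-2-en-1-yl)cycloheptane-1,3-dione (C2 epimers) | C=CCC1(C)C(=O)CC[C@](C)(O)CC1=O | intermediate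
12 | (5S)-5-hydroxy-2,5-dimethyl-2-[(1,2,4-trioxolan-3-yl)methyl]cycloheptane-1,3-dione | CC1(CC2OCOO2)C(=O)CC[C@](C)(O)CC1=O | intermediate
13 | 2-[(4S)-4-hydroxy-1,4-dimethyl-2,7-dioxocycloheptyl]acetaldehyde (C1 epimers) | O=CCC1(C)C(=O)CC[C@](C)(O)CC1=O | intermediate
14 | methyl 2-(bromomethyl)prop-2-enoate | C=C(CBr)C(=O)OC | starting material
15 | methyl (4S)-5-[(4S)-4-hydroxy-1,4-dimethyl-2,7-dioxocycloheptyl]-2-methylidene-4-(trimethylsilyloxy)pentanoate | C=C(C[C@H](CC1(C)C(=O)CC[C@](C)(O)CC1=O)O[Si](C)(C)C)C(=O)OC | intermediate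
16 | (5S)-5-hydroxy-2,5-dimethyl-2-{[(2S)-4-methylidene-5-oxooxolan-2-yl]methyl}cycloheptane-1,3-dione (C2 epimers) | C=C1C[C@H](CC2(C)C(=O)CC[C@](C)(O)CC2=O)OC1=O | intermediate
17 | (5S)-2-{[(2S)-4-(bromomethyl)-5-oxo-2,5-dihydrofuran-2-yl]methyl}-5-hydroxy-2,5-dimethylcycloheptane-1,3-dione (C2 epimers) | BrCC1=C[C@H](CC2(C)C(=O)CC[C@](C)(O)CC2=O)OC1=O | intermediate
18 | bromo{[(5S)-5-{[(4S)-4-hydroxy-1,4-dimethyl-2,7-dioxocycloheptyl]methyl}-2-oxo-2,5-dihydrofuran-3-yl]methyl}zinc | Br[Zn]CC1=C[C@H](CC2(C)C(=O)CC[C@](C)(O)CC2=O)OC1=O | intermediate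
19 | bromozinc 6-alkoxide of (4S,7S,8S)-4,6-dihydroxy-1-oxo-6,10-cyclogermacr-11(13)-en-12,8-olide (C6–C7 and C6–C10 bonds both present; C6 and C10 transient) | C=C1C(=O)O[C@H]2CC3(C)C(=O)CC[C@](C)(O)CC3(O[Zn]Br)[C@@H]12 | intermediate
20 | (4S,7S,8S,10R)-4-hydroxy-1,6-dioxogermacr-11(13)-en-12,8-olide (cis-fused lactone) | C=C1C(=O)O[C@H]2C[C@@H](C)C(=O)CC[C@](C)(O)CC(=O)[C@@H]12 | intermediate
21 | (4S,6R,7R,8S,10R)-4,6-dihydroxy-1-oxogermacr-11(13)-en-12,8-olide (C7 unchanged in space; its descriptor changes by priority only) | C=C1C(=O)O[C@H]2C[C@@H](C)C(=O)CC[C@](C)(O)C[C@@H](O)[C@@H]12 | intermediate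
22 | 2-methylpropanoyl chloride | CC(C)C(Cl)=O | starting material
23 | (3aS,4R,6S,10R,11aS)-6-hydroxy-6,10-dimethyl-3-methylidene-2,9-dioxododecahydrocyclodeca[b]furan-4-yl 2-methylpropanoate, i.e. (4S,6R,7S,8S,10R)-4-hydroxy-6-(2-methylpropanoyloxy)-1-oxogermacr-11(13)-en-12,8-olide | C=C1C(=O)O[C@H]2C[C@@H](C)C(=O)CC[C@](C)(O)C[C@@H](OC(=O)C(C)C)[C@@H]12 | target

**Summary**
Total step count: 11. Longest linear sequence: 11 steps (1 to 23; compounds 5, 10, 14 and 22 are bought).

Steps most likely to fail, each with a fallback: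

Step 8 (allylic bromination). The radical bromination may also attack positions α to the ketones, or the HBr formed may dehydrate the tertiary alcohol. The fallback sets out from 16 and uses ionic chemistry instead: bromine (1 equiv, CH2Cl2, −78 °C) adds across the exocyclic alkene to give the dibromide (5S)-2-{[(2S)-4-bromo-4-(bromomethyl)-5-oxooxolan-2-yl]methyl}-5-hydroxy-2,5-dimethylcycloheptane-1,3-dione F1. Triethylamine (0 °C) then removes HBr across C7–C11 to give the conjugated bromomethyl butenolide, and the route is rejoined at 17.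

Step 9 (the proposed zinc allylation/retro-aldol ring expansion). The allylzinc may attack C1 if the hemiketal does not mask it, the aldolate may not fragment, the exocyclic alkene of the base-sensitive β,γ-unsaturated C6 ketone may move into conjugation, or C10 may be protonated to the wrong epimer. The fallback uses the known fluoride-triggered allylsilane addition–fragmentation ring expansion and sets out from 17. Hexamethyldisilane with Pd(PPh3)4 (THF, 60 °C) converts the allylic bromide into the allylsilane (5S)-5-hydroxy-2,5-dimethyl-2-({(2S)-5-oxo-4-[(trimethylsilyl)methyl]-2,5-dihydrofuran-2-yl}methyl)cycloheptane-1,3-dione F2. TBAF (THF, −20 °C, then AcOH) then triggers addition of C7 to C6, and the free alkoxide fragments across C6–C10; the route is rejoined at 20.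

Step 10 (directed reduction). Delivery from the tertiary C4 hydroxyl in the macrocycle may be slow or give the 6α-alcohol. The fallback sets out from 20 and inverts the logic: chelation-controlled Narasaka–Prasad reduction (Et2BOMe, NaBH4, THF–MeOH, −78 °C) deliberately gives the 1,3-syn diol (4S,6S,7R,8S,10R)-4,6-dihydroxy-1-oxogermacr-11(13)-en-12,8-olide F3. Mitsunobu esterification with 2-methylpropanoic acid (PPh3, DIAD, toluene, 0 °C) then installs the ester with inversion at C6, and the route is rejoined at 23.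

Further compounds
F1 | step 8 | (5S)-2-{[(2S)-4-bromo-4-(bromomethyl)-5-oxooxolan-2-yl]methyl}-5-hydroxy-2,5-dimethylcycloheptane-1,3-dione | BrCC1(Br)C[C@H](CC2(C)C(=O)CC[C@](C)(O)CC2=O)OC1=O
F2 | step 9 | (5S)-5-hydroxy-2,5-dimethyl-2-({(2S)-5-oxo-4-[(trimethylsilyl)methyl]-2,5-dihydrofuran-2-yl}methyl)cycloheptane-1,3-dione | C[Si](C)(C)CC1=C[C@H](CC2(C)C(=O)CC[C@](C)(O)CC2=O)OC1=O
F3 | step 10 | (4S,6S,7R,8S,10R)-4,6-dihydroxy-1-oxogermacr-11(13)-en-12,8-olide | C=C1C(=O)O[C@H]2C[C@@H](C)C(=O)CC[C@](C)(O)C[C@H](O)[C@@H]12
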